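The route hinges on cutting ring C (the CO2Me-bearing ring) at C1–C6 and C3–C4 after adding two hydrogens in thought. The resorcinol pattern O2/O4, the C1 ester and the C6 methyl then match methyl 6-methyl-2,4-dioxocyclohexane-1-carboxylate. A single methoxide-mediated Michael–Dieckmann reaction of two unprotected commercial esters, methyl acetoacetate and methyl crotonate, makes both bonds and the whole carbocycle. In this non-aromatic ring the reactive sites differ in kind: O4 is the open end of an acidic 1,3-dione, while C1 lies between ketone and ester. The benzyl-protected ring A–ring B acid chloride is therefore placed on O4, C1–C6 is dehydrogenated by selenoxide elimination, and hydrogenolysis finishes.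

Key step: step 7

Assumption: the target is achiral, so all dihydro ring C compounds are carried as racemates with one enantiomer drawn, and the Michael–Dieckmann product is written as one tautomer of a rapidly equilibrating enol/dione set.

Step 1
Reactants: 1 methyl orsellinate (methyl 2,4-dihydroxy-6-methylbenzoate)
Product: 2 methyl everninate (methyl 2-hydroxy-4-methoxy-6-methylbenzoate)
Conditions: MeI (1.05 equiv), K2CO3, acetone, reflux
Reagents that add atoms: iodomethane, CI
Why: Williamson O-methylation, in which the C2 hydroxyl is tied up in a hydrogen bond to the ester carbonyl, so one equivalent of MeI should alkylate only the free and more acidic C4 phenol.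

Step 2
Reactants: 2 methyl everninate
Product: 3 methyl 2-(benzyloxy)-4-methoxy-6-methylbenzoate
Conditions: BnBr, K2CO3, DMF, 60 °C
Reagents that add atoms: benzyl bromide, BrCc1ccccc1
Why: Williamson benzylation in a dipolar solvent with heating overcomes the chelate and caps the only remaining phenol with a group that neutral hydrogenolysis removes at the end.

Step 3
Reactants: 3 methyl 2-(benzyloxy)-4-methoxy-6-methylbenzoate
Product: 4 2-(benzyloxy)-4-methoxy-6-methylbenzoic acid
Conditions: KOH, DMSO–H2O, 100 °C; then aq. HCl, 0 °C
Reagents that add atoms: potassium hydroxide, [K+].[OH-]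
Why: Saponification of a di-ortho-substituted benzoate is slow but should go with poorly solvated hydroxide in hot aqueous DMSO, the ethers being inert to base and cold acidification avoiding decarboxylation.

Step 4
Reactants: 4 2-(benzyloxy)-4-methoxy-6-methylbenzoic acid; 5 2,4-dihydroxy-6-methylbenzaldehyde
Product: 7 4-formyl-3-hydroxy-5-methylphenyl 2-(benzyloxy)-4-methoxy-6-methylbenzoate, via acyl trifluoroacetate 6 (not isolated)
Conditions: (CF3CO)2O, toluene, rt
Reagents that add atoms: none
Why: Mixed-anhydride esterification (the trifluoroacetic anhydride depside coupling) activates the hindered, electron-rich acid, which should acylate the free C4 phenol of 5, because the C2 phenol is hydrogen-bonded to the formyl group and the formyl group deactivates the ring toward C-acylation.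

Step 5
Reactants: 7 4-formyl-3-hydroxy-5-methylphenyl 2-(benzyloxy)-4-methoxy-6-methylbenzoate
Product: 8 4-formyl-3-methoxy-5-methylphenyl 2-(benzyloxy)-4-methoxy-6-methylbenzoate
Conditions: MeI, K2CO3, DMF, rt
Reagents that add atoms: iodomethane, CI
Why: Williamson methylation of the single free phenol sets the ring B methoxy group, the di-ortho-substituted aryl ester resists anhydrous carbonate, and the benzyl cap on ring A excludes a Smiles rearrangement.

Step 6
Reactants: 8 4-formyl-3-methoxy-5-methylphenyl 2-(benzyloxy)-4-methoxy-6-methylbenzoate
Product: 9 4-{[2-(benzyloxy)-4-methoxy-6-methylbenzoyl]oxy}-2-methoxy-6-methylbenzoic acid (protected ring A–ring B acid)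
Conditions: NaClO2, NaH2PO4, 2-methyl-2-butene, t-BuOH–THF–H2O, rt
Reagents that add atoms: sodium chlorite, [Na+].[O-]Cl=O
Why: Pinnick oxidation raises the aldehyde to the acid in a weakly acidic buffer that spares the aryl ester and the benzyl ether, so the ring B carboxyl appears without any ester cleavage, and the alkene scavenger intercepts the hypochlorite by-product before it can chlorinate a ring.

Step 7
Reactants: 10 methyl acetoacetate; 11 methyl (E)-crotonate
Product: 14 racemic trans methyl 2-hydroxy-6-methyl-4-oxocyclohex-2-ene-1-carboxylate (methyl dihydroorsellinate; rel-(1R,6S)), via Michael adduct 12 (not isolated), via sodium dionate 13 (not isolated)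
Conditions: NaOMe (1.05 equiv), MeOH, reflux; then aq. HCl, 0 °C
Reagents that add atoms: none
Why: Methoxide deprotonates 10 at its central carbon and this stabilised enolate adds 1,4 to 11 to form C1–C6 (adduct 12); proton transfer then populates the terminal enolate of the acetyl group, whose carbon attacks the former crotonate ester, expels methoxide and forms C3–C4. The closest known reaction type is the classical Michael–Dieckmann (Claisen) annulation of acetoacetates with crotonates to dihydroorsellinates. The single ring closes in the favoured 6-(enolendo)-exo-trig mode, and every other enolate/carbonyl pairing in 12 would give a four-membered ring. All earlier events are reversible, and deprotonation of the new 1,3-dione to salt 13 drains the equilibria toward the six-membered product until acid liberates 14. C6 arises from achiral partners without facial bias (racemate), whereas C1 is an epimerisable β-keto ester carbon that should settle under methoxide trans to the C6 methyl with both groups equatorial; both centres are erased in step 9. The step needs a clean assignment of donor and acceptor roles, which is secured because only 10 has a doubly activated CH2 and only 11 has an electrophilic alkene, and matching methoxide to methyl esters makes transesterification invisible.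

Step 8
Reactants: 9 protected ring A–ring B acid; 14 methyl dihydroorsellinate
Product: 16 racemic trans methyl 4-[(4-{[2-(benzyloxy)-4-methoxy-6-methylbenzoyl]oxy}-2-methoxy-6-methylbenzoyl)oxy]-6-methyl-2-oxocyclohex-3-ene-1-carboxylate (O4 enol ester; rel-(1R,6S)), via acid chloride 15 (not isolated)
Conditions: (COCl)2, cat. DMF, CH2Cl2, 0 °C to rt, evaporate; then 14 (1.3 equiv), Et3N, CH2Cl2, −10 °C to rt
Reagents that add atoms: none
Why: Enol ester formation by O-acylation of a cyclic 1,3-dione with an acid chloride: 14 reacts through the enolate delocalised over O2–C2–C3–C4–O4 whichever tautomer is drawn, the bulky di-ortho-substituted aroyl chloride should choose O4 (flanked only by C5H2) over O2 (crowded by the ester-bearing C1), the bias known from enol derivatisation of 4-substituted cyclohexane-1,3-diones, while omitting DMAP or cyanide prevents O-to-C3 acyl migration and keeping 15 limiting prevents a second acylation.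

Step 9
Reactants: 16 O4 enol ester
Product: 20 methyl 4-[(4-{[2-(benzyloxy)-4-methoxy-6-methylbenzoyl]oxy}-2-methoxy-6-methylbenzoyl)oxy]-2-hydroxy-6-methylbenzoate (ring A O-benzyl tridepside), via C1 selenide 17 (not isolated), via selenoxide 18 (not isolated), via cross-conjugated dienone 19 (not isolated)
Conditions: PhSeCl (1.1 equiv), pyridine, CH2Cl2, 0 °C; then 30% aq. H2O2 (excess), 0 °C to rt
Reagents that add atoms: none
Why: α-Selenenylation of a β-keto ester followed by selenoxide syn elimination, the known way from 2-oxocyclohex-3-ene-1-carboxylates to salicylates: C1 is the only doubly activated sp3 carbon of 16, selenium should enter anti to the C6 methyl and thus syn to H6, the sole β-hydrogen of selenoxide 18, and dienone 19 tautomerises (H5 to O2) to the chelated phenol at or below room temperature, where the hindered aryl esters and the benzyl ether are safe and both stereocentres disappear.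

Step 10
Reactants: 20 ring A O-benzyl tridepside
Product: 21 target, methyl 2-hydroxy-4-({4-[(2-hydroxy-4-methoxy-6-methylbenzoyl)oxy]-2-methoxy-6-methylbenzoyl}oxy)-6-methylbenzoate
Conditions: H2 (1 atm), 10% Pd/C, EtOAc, rt
Reagents that add atoms: none
Why: Catalytic hydrogenolysis of the benzyl aryl ether under neutral conditions, the standard closing move of depside synthesis, should free the ring A phenol while aryl esters, methyl ester and methyl ethers stay intact.

Compound list
1 | methyl orsellinate (methyl 2,4-dihydroxy-6-methylbenzoate) | COC(=O)c1c(C)cc(O)cc1O | starting material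
2 | methyl everninate (methyl 2-hydroxy-4-methoxy-6-methylbenzoate) | COC(=O)c1c(C)cc(OC)cc1O | intermediate
3 | methyl 2-(benzyloxy)-4-methoxy-6-methylbenzoate | COC(=O)c1c(C)cc(OC)cc1OCc1ccccc1 | intermediate
4 | 2-(benzyloxy)-4-methoxy-6-methylbenzoic acid | OC(=O)c1c(C)cc(OC)cc1OCc1ccccc1 | intermediate
5 | 2,4-dihydroxy-6-methylbenzaldehyde | O=Cc1c(C)cc(O)cc1O | starting material
6 | 2-(benzyloxy)-4-methoxy-6-methylbenzoic trifluoroacetic anhydride (not isolated) | O=C(OC(=O)C(F)(F)F)c1c(C)cc(OC)cc1OCc1ccccc1 | intermediate
7 | 4-formyl-3-hydroxy-5-methylphenyl 2-(benzyloxy)-4-methoxy-6-methylbenzoate | O=Cc1c(C)cc(OC(=O)c2c(C)cc(OC)cc2OCc2ccccc2)cc1O | intermediate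
8 | 4-formyl-3-methoxy-5-methylphenyl 2-(benzyloxy)-4-methoxy-6-methylbenzoate | O=Cc1c(C)cc(OC(=O)c2c(C)cc(OC)cc2OCc2ccccc2)cc1OC | intermediate
9 | 4-{[2-(benzyloxy)-4-methoxy-6-methylbenzoyl]oxy}-2-methoxy-6-methylbenzoic acid | OC(=O)c1c(C)cc(OC(=O)c2c(C)cc(OC)cc2OCc2ccccc2)cc1OC | intermediate
10 | methyl acetoacetate | COC(=O)CC(C)=O | starting material
11 | methyl (E)-crotonate | C/C=C/C(=O)OC | starting material
12 | dimethyl 2-acetyl-3-methylpentanedioate (diastereomer mixture, C2 epimerisable, not isolated) | COC(=O)CC(C)C(C(C)=O)C(=O)OC | intermediate
13 | sodium enolate of 14 (racemic, trans, not isolated) | COC(=O)[C@@H]1[C@@H](C)CC(=O)C=C1[O-].[Na+] | intermediate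
14 | racemic trans methyl 2-hydroxy-6-methyl-4-oxocyclohex-2-ene-1-carboxylate, rel-(1R,6S) | COC(=O)[C@@H]1[C@@H](C)CC(=O)C=C1O | intermediate
15 | 4-{[2-(benzyloxy)-4-methoxy-6-methylbenzoyl]oxy}-2-methoxy-6-methylbenzoyl chloride (not isolated) | ClC(=O)c1c(C)cc(OC(=O)c2c(C)cc(OC)cc2OCc2ccccc2)cc1OC | intermediate
16 | racemic trans O4 enol ester, rel-(1R,6S) | COC(=O)[C@@H]1[C@@H](C)CC(OC(=O)c2c(C)cc(OC(=O)c3c(C)cc(OC)cc3OCc3ccccc3)cc2OC)=CC1=O | intermediate
17 | racemic 1-(phenylselanyl) derivative of 16, PhSe trans to the C6 methyl and cis to H6, rel-(1R,6S) (not isolated) | COC(=O)[C@@]1([Se]c2ccccc2)[C@@H](C)CC(OC(=O)c2c(C)cc(OC(=O)c3c(C)cc(OC)cc3OCc3ccccc3)cc2OC)=CC1=O | intermediate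
18 | selenoxide of 17, both configurations at selenium (not isolated) | COC(=O)[C@@]1([Se](=O)c2ccccc2)[C@@H](C)CC(OC(=O)c2c(C)cc(OC(=O)c3c(C)cc(OC)cc3OCc3ccccc3)cc2OC)=CC1=O | intermediate
19 | cross-conjugated dienone with C1=C6 and C3=C4, C2 ketone, C5H2 (not isolated) | COC(=O)C1=C(C)CC(OC(=O)c2c(C)cc(OC(=O)c3c(C)cc(OC)cc3OCc3ccccc3)cc2OC)=CC1=O | intermediate
20 | ring A O-benzyl tridepside | COC(=O)c1c(C)cc(OC(=O)c2c(C)cc(OC(=O)c3c(C)cc(OC)cc3OCc3ccccc3)cc2OC)cc1O | intermediate
21 | target tridepside CNP0357736.0 | COC(=O)c1c(C)cc(OC(=O)c2c(C)cc(OC(=O)c3c(C)cc(OC)cc3O)cc2OC)cc1O | target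

Total step count: 10.
Longest linear sequence: 9 steps (steps 1–6, then 8–10). Step 7 is a one-step side branch.

Steps most likely to fail

Step 9. Four processes could spoil it:
- Selenium may be delivered to the methyl-bearing face, which leaves no syn hydrogen for elimination.
- Selenenylation may compete at C3 or C5.
- The acyl group may be transferred away from the vinylogous anhydride under pyridine or peroxide.
- The freshly formed phenol may be selenenylated again.

The fallback sets out from 16 and removes the two ring hydrogens by hydride abstraction instead of syn elimination. DDQ in dioxane at 80–100 °C should act on the chelated enol tautomer of 16, which is a cyclohexa-1,3-diene, and lead directly to 20. This needs no particular configuration at C1 and makes no new compound (F0).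

Step 8. Acylation at O2 may compete with O4, a second acylation may occur through the C1 enolate, or the acyl group may migrate from oxygen to C3. The fallback sets out from 14 and aromatizes before acylating. Bromination and dehydrobromination with Br2 in AcOH should give methyl 3,5-dibromo-2,4-dihydroxy-6-methylbenzoate F1. Hydrogenolysis (H2, Pd/C, NaOAc, MeOH) strips its bromines to give methyl orsellinate 1. Acid chloride 15 then acylates the free C4 phenol of 1 (pyridine, CH2Cl2), with site control coming from the chelated C2 phenol. The route is rejoined at 20.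

Step 6. The hypochlorite by-product may chlorinate the electron-rich rings, or the di-ortho-substituted aldehyde may oxidise sluggishly. The fallback sets out from 4 and 1 and keeps the ring B carboxyl at the acid oxidation level throughout.
- Acyl trifluoroacetate 6, generated as in step 4, should acylate the free C4 phenol of 1 to give methyl 4-{[2-(benzyloxy)-4-methoxy-6-methylbenzoyl]oxy}-2-hydroxy-6-methylbenzoate F2.
- MeI/K2CO3 in DMF should then give methyl 4-{[2-(benzyloxy)-4-methoxy-6-methylbenzoyl]oxy}-2-methoxy-6-methylbenzoate F3.
- The methyl ester alone is dealkylated by SN2 attack of iodide on its methyl carbon (LiI, pyridine, reflux; acid work-up). This mode of cleavage cannot touch the aryl ester, and the route is rejoined at 9.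

Further compounds
F0 | step 9 | none | none
F1 | step 8 | methyl 3,5-dibromo-2,4-dihydroxy-6-methylbenzoate | COC(=O)c1c(C)c(Br)c(O)c(Br)c1O
F2 | step 6 | methyl 4-{[2-(benzyloxy)-4-methoxy-6-methylbenzoyl]oxy}-2-hydroxy-6-methylbenzoate | COC(=O)c1c(C)cc(OC(=O)c2c(C)cc(OC)cc2OCc2ccccc2)cc1O
F3 | step 6 | methyl 4-{[2-(benzyloxy)-4-methoxy-6-methylbenzoyl]oxy}-2-methoxy-6-methylbenzoate | COC(=O)c1c(C)cc(OC(=O)c2c(C)cc(OC)cc2OCc2ccccc2)cc1OC
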